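Larch was slow: after 10.0 min it had put 61.0 % of its D into G. So I reckoned with the part of D reacted and not with the whole charge.

| flask | D | E | remark | time |
|---|---|---|---|---|
| larch | 0.030 M (fed, over 2.5 min) | 0.18 mol% | run made earlier; the fed solution adds 0.50 times the starting volume |  |
| cedar | 0.040 M (fed, over 2.5 min) | 0.18 mol% | run made earlier; the fed solution adds 0.50 times the starting volume |  |
| winter | 0.020 M (fed, over 2.5 min) | 0.18 mol% | the fed solution adds 0.50 times the starting volume | 15 min |
| dawn | 0.020 M (fed, over 2.5 min) | 0.8 mol% | the fed solution adds 0.50 times the starting volume | 15 min |

- larch (time / min: G / %): 2.00: 13.0; 4.00: 32.8; 5.00: 39.7; 8.00: 54.1; 10.0: 61.0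
- cedar (time / min: G / %): 0.833: 3.5; 2.50: 20.0; 4.00: 35.8; 6.00: 49.2; 10.0: 65.7

(readings scatter by 0.5 percentage points)

- charges are per starting volume, the dose included; the dosed solution carries all of it
- the average divides the monomer in chains by the number of chains, living and dead together; two radicals that join make one chain
- the earlier runs do not show the number of chains; that part of a forecast is a guess
- percentages count the whole charge, also what has not yet gone in

1. which of the two ends with the longer chains by the average number of monomer units in a chain (living and dead chains, two that joined counted as one) ("neither" if they lie within 10 %) (winter / dawn / neither)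
2. average number of monomer units in a chain (living and dead chains, two that joined counted as one) at the end, winter
3. average number of monomer units in a chain (living and dead chains, two that joined counted as one) at the end, dawn

I folded the recipe into one number, ρ, the D charged per E charged, which is the length if D were used up and each E ended as one chain (a guess: E gives two radicals, and two radicals make one chain). Then length ≈ xρ, with x the part of D reacted:

ρ(winter) = 556, ρ(dawn) = 125

For x I used θ, minus the logarithm of the share of D unreacted. I took radicals as pairing off as fast as they form (quasi-steady state), so θ goes as the square root of E in the flask. Cedar over larch at 10.0 min gave 1.14, against a root of 1.15. Holding larch's last slope, 0.0815 min⁻¹, up to 15 min and scaling: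

θ(winter) = 1.10, x = 66.8 %, length 371

θ(dawn) = 2.32, x = 90.2 %, length 113

One number was not quite enough. Larch's slope had already fallen to that last value from 0.108 min⁻¹, so holding it puts my x high, while any unsplit E means fewer chains. These errors pull opposite ways.

The forecast said winter, with 450 and 180: “Assuming one chain per E (a guess), winter has about 0.77 E and dawn about 0.6 E”. Its lengths stood above mine .

The flask gave winter, with 368 against 116.

    D + J → X + G (k = 1.80 × 10⁶ L mol⁻¹ s⁻¹)
    D + X → G + X, rate k2*[X]*[D] (k = 2.00 × 10⁵ L mol⁻¹ s⁻¹)
    E → 2 J (k = 0.00320 s⁻¹)
    2 X → Z (k = 5.40 × 10⁸ L mol⁻¹ s⁻¹)

The gap comes from the difference in loading of E: dawn gave 116, and the same flask with that difference taken away, at winter's loading, gave 368. Winter's ρ with its 37 % of D left gives 350, and dividing by the E spent, with 5.6 % of E left in winter, gives 371. A neighbour flask, winter with 0.034 M of D, keeps winter's ρ; with 28 % of D and 5.6 % of E left, ρ gives 424, and the computed length is 425.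

(Readings and results are calculated with constants of no real substance.)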